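**Retrosynthetic overview**

- The target is methyl 3-O-acetyl-4,5-bis-O-[(R)-2-methylbutanoyl]shikimate. The three acyl groups go on last, onto a core protected as 3,4-acetonide and 5-silyl ether; orthoacetate opening of the cis-3,4-diol puts the acetate on the pseudoaxial O3.
- The C1=C2 enoate comes from an enol triflate, which comes from a cyclic β-keto ester with its ketone at C2.
- The strategy rests on one feature: C1, which carries the ester carbon C7, lies between C2 and the only ring methylene C6, while C3, C4 and C5 are contiguous oxygenated stereocentres. C1 and C7 are therefore removed as methyl diazoacetate (disconnect C1–C2 and C1–C6, reconnect C2–C6), which leaves a cyclopentanone already holding C3, C4 and C5.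
- The cyclopentanone comes from anti-dihydroxylation and acetonide protection of (R)-4-silyloxycyclopentenone. The only carbocycle, the six-membered ring, is formed in step 4 by one-carbon expansion of the five-membered ring; the dioxolane of steps 2–9 is only a protecting ring.

Key step: step 4

Remark on the chemistry: ring atoms are numbered as in shikimic acid (C1 ester-bearing sp2 carbon, C2 vinylic CH, C3 acetate carbon, C4 and C5 2-methylbutanoate carbons, C6 CH2, C7 ester carbon). The target is then (3R,4S,5R), with 3,4-cis and 4,5-trans oxygens and both side chains (R). Compounds 1, 4 and 11 are assumed to be commercial.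

**Route**

Step 1
Reactants: 1 (R)-4-(tert-butyldimethylsilyloxy)cyclopent-2-en-1-one
Product: 2 (2S,3R,4R)-4-(tert-butyldimethylsilyloxy)-2,3-dihydroxycyclopentan-1-one (2,3-cis diol trans to the silyloxy group; used crude)
Conditions: K2OsO4·2H2O (cat.), NMO, citric acid, t-BuOH/H2O 1:1, rt
Reagents that add atoms: N-methylmorpholine N-oxide, C[N+]1([O-])CCOCC1; water, O
Why: Upjohn-type catalytic syn-dihydroxylation (citric acid-buffered variant for electron-poor alkenes) should deliver both oxygens to the enone face opposite the C4 silyloxy group, which sets C2 and C3 cis to each other and trans to C4–O.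

Step 2
Reactants: 2 (2S,3R,4R)-4-(tert-butyldimethylsilyloxy)-2,3-dihydroxycyclopentan-1-one
Product: 3 (2S,3R,4R)-4-(tert-butyldimethylsilyloxy)-2,3-(isopropylidenedioxy)cyclopentan-1-one
Conditions: 2,2-dimethoxypropane, PPTS (cat.), acetone, rt
Reagents that add atoms: 2,2-dimethoxypropane, COC(C)(C)OC
Why: Acid-catalysed acetonide formation (transketalisation) should close the cis-2,3-diol to the cis-fused dioxolane under conditions mild enough to spare the β-oxygenated ketone and the silyl ether; no stereocentre changes.

Step 3
Reactants: 4 glycine methyl ester hydrochloride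
Product: 5 methyl diazoacetate (kept as a dried, titrated CH2Cl2 solution; not distilled)
Conditions: NaNO2, H2SO4 (cat.), H2O/CH2Cl2, −5 to 0 °C
Reagents that add atoms: sodium nitrite, [Na+].[O-]N=O
Why: Diazotisation of an α-amino ester: N-nitrosation and dehydration give the diazonium ion, which loses its acidic α-proton to the ester-stabilised diazo compound that passes into the organic phase as it forms.

Step 4
Reactants: 3 (2S,3R,4R)-4-(tert-butyldimethylsilyloxy)-2,3-(isopropylidenedioxy)cyclopentan-1-one; 5 methyl diazoacetate
Product: 7 methyl 5-(tert-butyldimethylsilyloxy)-2-hydroxy-3,4-(isopropylidenedioxy)cyclohex-1-ene-1-carboxylate (chelated enol of the β-keto ester; shikimate configuration at C3/C4/C5), via diazonium betaine 6 (not isolated)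
Conditions: BF3·OEt2, CH2Cl2, −78 → −20 °C; aq. NaHCO3 quench
Reagents that add atoms: methyl diazoacetate (5), COC(=O)C=[N+]=[N-]
Why: BF3 activates the ketone of 3, the nucleophilic diazo carbon of 5 adds to it to give the β-oxido diazonium betaine 6, and a ring carbon then shifts 1,2 onto the diazonium-bearing carbon as N2 leaves; this is the Lewis acid-promoted diazoacetate homologation of a cycloalkanone (Tiffeneau–Demjanov type). The six-membered ring is not closed by a new cyclisation but arises by ring expansion: the old C(=O)–CH2 bond is broken and the inserted carbon C1 ends up bonded to both C2 and C6. No lasting stereocentre is created, because C3, C4 and C5 are untouched and the new C1 centre is erased on enolisation to 7. The step needs migration of the methylene carbon and not of the α-alkoxy carbon; the dioxolane oxygen lowers the migratory aptitude of that carbon inductively, and the less substituted carbon is in any case the one that normally moves in these homologations. Low temperature and the absence of base should keep the β-silyloxy ketone from eliminating silanol and the acetonide from opening, and the enolised product is too weakly electrophilic to take up a second diazoacetate.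

Step 5
Reactants: 7 methyl 5-(tert-butyldimethylsilyloxy)-2-hydroxy-3,4-(isopropylidenedioxy)cyclohex-1-ene-1-carboxylate
Product: 8 methyl 5-(tert-butyldimethylsilyloxy)-3,4-(isopropylidenedioxy)-2-(trifluoromethylsulfonyloxy)cyclohex-1-ene-1-carboxylate
Conditions: Tf2O, i-Pr2NEt, CH2Cl2, −78 °C
Reagents that add atoms: trifluoromethanesulfonic anhydride, O=S(=O)(OS(=O)(=O)C(F)(F)F)C(F)(F)F
Why: Enol triflate formation: the hindered amine generates the ester-conjugated enolate, which should be sulfonylated on oxygen at low temperature and so fixes the double bond between C1 and C2.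

Step 6
Reactants: 8 methyl 5-(tert-butyldimethylsilyloxy)-3,4-(isopropylidenedioxy)-2-(trifluoromethylsulfonyloxy)cyclohex-1-ene-1-carboxylate
Product: 9 methyl 5-O-(tert-butyldimethylsilyl)-3,4-O-isopropylidene-shikimate
Conditions: Pd(OAc)2 (cat.), PPh3, HCO2H, n-Bu3N, DMF, 60 °C
Reagents that add atoms: none
Why: Palladium-catalysed formate reduction of a vinyl triflate (Cacchi-type hydrogenolysis): oxidative addition, formate exchange, decarboxylation to the palladium hydride and reductive elimination should replace OTf by H without moving the C1=C2 double bond or touching C3–C5.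

Step 7
Reactants: 9 methyl 5-O-(tert-butyldimethylsilyl)-3,4-O-isopropylidene-shikimate
Product: 10 methyl 3,4-O-isopropylidene-shikimate
Conditions: HF·pyridine, pyridine, THF, 0 °C → rt
Reagents that add atoms: none
Why: Fluoride-mediated silyl ether cleavage under buffered, non-basic conditions should free the C5 hydroxyl while avoiding base-induced elimination or aromatisation of the shikimate ring and leaving the acetonide and methyl ester in place.

Step 8
Reactants: 10 methyl 3,4-O-isopropylidene-shikimate; 11 (R)-2-methylbutanoic acid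
Product: 12 methyl 3,4-O-isopropylidene-5-O-[(R)-2-methylbutanoyl]shikimate
Conditions: DCC, DMAP (cat.), CH2Cl2, 0 °C → rt
Reagents that add atoms: (R)-2-methylbutanoic acid (11), CC[C@@H](C)C(=O)O
Why: Steglich esterification should acylate the only free hydroxyl (C5) with retention at the carbinol carbon, and low temperature with catalytic DMAP should keep the α-stereocentre of the acid from epimerising.

Step 9
Reactants: 12 methyl 3,4-O-isopropylidene-5-O-[(R)-2-methylbutanoyl]shikimate
Product: 13 methyl 5-O-[(R)-2-methylbutanoyl]shikimate (free cis-3,4-diol)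
Conditions: AcOH/H2O 4:1, 60 °C
Reagents that add atoms: none
Why: Acid-catalysed hydrolysis of the isopropylidene acetal should free the diol; the carboxylic esters and the enoate tolerate warm aqueous acetic acid, and acyl migration is slow under acidic conditions.

Step 10
Reactants: 13 methyl 5-O-[(R)-2-methylbutanoyl]shikimate
Product: 15 methyl 3-O-acetyl-5-O-[(R)-2-methylbutanoyl]shikimate, via cyclic orthoacetate 14 (not isolated)
Conditions: MeC(OMe)3, CSA (cat.), CH2Cl2, rt; then 80% aq. AcOH, rt
Reagents that add atoms: trimethyl orthoacetate, CC(OC)(OC)OC; water, O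
Why: Cyclic orthoester formation on the cis-3,4-diol followed by mild acid hydrolysis (regioselective orthoester opening) should give the axial ester and equatorial alcohol; in the shikimate half-chair O3 is pseudoaxial and O4 equatorial, so the acetate should end up on O3.

Step 11
Reactants: 15 methyl 3-O-acetyl-5-O-[(R)-2-methylbutanoyl]shikimate; 11 (R)-2-methylbutanoic acid
Product: 16 methyl (3R,4S,5R)-3-acetoxy-4,5-bis{[(2R)-2-methylbutanoyl]oxy}cyclohex-1-ene-1-carboxylate (CNP0132712.1)
Conditions: DCC, DMAP (cat.), CH2Cl2, 0 °C → rt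
Reagents that add atoms: (R)-2-methylbutanoic acid (11), CC[C@@H](C)C(=O)O
Why: Steglich esterification of the remaining C4 hydroxyl should complete the target with retention at C4 and at the α-carbon of the acid.

**Compound list**

1 | (R)-4-(tert-butyldimethylsilyloxy)cyclopent-2-en-1-one | O=C1C=C[C@H](O[Si](C)(C)C(C)(C)C)C1 | starting material
2 | (2S,3R,4R)-4-(tert-butyldimethylsilyloxy)-2,3-dihydroxycyclopentan-1-one | O[C@@H]1[C@H](O)C(=O)C[C@H]1O[Si](C)(C)C(C)(C)C | intermediate
3 | (2S,3R,4R)-4-(tert-butyldimethylsilyloxy)-2,3-(isopropylidenedioxy)cyclopentan-1-one | CC1(C)O[C@@H]2[C@H](O1)C(=O)C[C@H]2O[Si](C)(C)C(C)(C)C | intermediate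
4 | glycine methyl ester hydrochloride | COC(=O)CN.Cl | starting material
5 | methyl diazoacetate | COC(=O)C=[N+]=[N-] | intermediate
6 | diazonium betaine from addition of 5 to the ketone of 3 (BF3 on the oxido oxygen omitted; the two new centres unassigned) | CC1(C)O[C@@H]2[C@H](O1)C([O-])(C(C(=O)OC)[N+]#N)C[C@H]2O[Si](C)(C)C(C)(C)C | intermediate (not isolated)
7 | methyl 5-(tert-butyldimethylsilyloxy)-2-hydroxy-3,4-(isopropylidenedioxy)cyclohex-1-ene-1-carboxylate, enol form of the β-keto ester, shikimate configuration at C3, C4, C5 | CC1(C)O[C@@H]2[C@H](O1)C(O)=C(C(=O)OC)C[C@H]2O[Si](C)(C)C(C)(C)C | intermediate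
8 | methyl 5-(tert-butyldimethylsilyloxy)-3,4-(isopropylidenedioxy)-2-(trifluoromethylsulfonyloxy)cyclohex-1-ene-1-carboxylate | CC1(C)O[C@@H]2[C@H](O1)C(OS(=O)(=O)C(F)(F)F)=C(C(=O)OC)C[C@H]2O[Si](C)(C)C(C)(C)C | intermediate
9 | methyl 5-O-(tert-butyldimethylsilyl)-3,4-O-isopropylidene-shikimate | CC1(C)O[C@@H]2[C@H](O1)C=C(C(=O)OC)C[C@H]2O[Si](C)(C)C(C)(C)C | intermediate
10 | methyl 3,4-O-isopropylidene-shikimate | CC1(C)O[C@@H]2[C@H](O1)C=C(C(=O)OC)C[C@H]2O | intermediate
11 | (R)-2-methylbutanoic acid | CC[C@@H](C)C(=O)O | starting material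
12 | methyl 3,4-O-isopropylidene-5-O-[(R)-2-methylbutanoyl]shikimate | CC1(C)O[C@@H]2[C@H](O1)C=C(C(=O)OC)C[C@H]2OC(=O)[C@H](C)CC | intermediate
13 | methyl 5-O-[(R)-2-methylbutanoyl]shikimate | O[C@@H]1[C@H](O)C=C(C(=O)OC)C[C@H]1OC(=O)[C@H](C)CC | intermediate
14 | 3,4-O-(1-methoxyethylidene) cyclic orthoacetate of 13 (epimers at the orthoester carbon) | COC1(C)O[C@@H]2[C@H](O1)C=C(C(=O)OC)C[C@H]2OC(=O)[C@H](C)CC | intermediate (not isolated)
15 | methyl 3-O-acetyl-5-O-[(R)-2-methylbutanoyl]shikimate | O[C@@H]1[C@H](OC(C)=O)C=C(C(=O)OC)C[C@H]1OC(=O)[C@H](C)CC | intermediate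
16 | methyl (3R,4S,5R)-3-acetoxy-4,5-bis{[(2R)-2-methylbutanoyl]oxy}cyclohex-1-ene-1-carboxylate | CC[C@@H](C)C(=O)O[C@@H]1[C@H](OC(C)=O)C=C(C(=O)OC)C[C@H]1OC(=O)[C@H](C)CC | target

**Step count and risks**

Total step count: 11. Longest linear sequence: 10 steps (1 → 16 through steps 1, 2 and 4–11); step 3 is a one-step side branch.

Steps most likely to fail:

1. Step 4 (ring expansion). The α-alkoxy carbon may migrate in competition with the methylene, or the Lewis acid may open the acetonide or trigger loss of silanol before insertion. The fallback sets out from 3 and separates addition from migration, with no Lewis acid. Methyl diazoacetate 5 is deprotonated with LDA in THF at −78 °C and added to the ketone in an aldol-type addition. This gives methyl 2-diazo-2-[4-(tert-butyldimethylsilyloxy)-1-hydroxy-2,3-(isopropylidenedioxy)cyclopentyl]acetate F1. Catalytic Rh2(OAc)4 in CH2Cl2 at rt then forms the rhodium carbenoid, and 1,2-shift of the ring methylene with loss of N2 should give β-keto ester 7, where the route is rejoined.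

2. Step 11 (C4 acylation). The acetate may migrate from O3 to the free, flanked O4 under the nucleophilic catalyst while the hindered acylation is slow, giving positional isomers. The fallback sets out from 13 and installs the acetate last. Selective silylation of the less hindered allylic O3 (TBSCl, imidazole, DMF, 0 °C) gives methyl 3-O-(tert-butyldimethylsilyl)-5-O-[(R)-2-methylbutanoyl]shikimate F2. Steglich acylation of the C4 hydroxyl with 11 gives methyl 3-O-(tert-butyldimethylsilyl)-4,5-bis-O-[(R)-2-methylbutanoyl]shikimate F3. HF·pyridine removes the silyl group to give methyl 4,5-bis-O-[(R)-2-methylbutanoyl]shikimate F4. Acetylation (Ac2O, pyridine, cat. DMAP) then gives 16.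

3. Step 1 (enone dihydroxylation). Osmylation of the electron-poor alkene may be slow, the dihydroxy ketone may undergo β-elimination, and facial control may be incomplete. The fallback sets out from 1 and moves the dihydroxylation to an electron-rich alkene. Luche reduction (NaBH4, CeCl3·7H2O, MeOH, −78 °C; hydride anti to the silyloxy group) gives (1S,4R)-cis-4-(tert-butyldimethylsilyloxy)cyclopent-2-en-1-ol F5. Upjohn dihydroxylation anti to both oxygen substituents gives 4-(tert-butyldimethylsilyloxy)cyclopentane-1,2,3-triol F6 (2,3-diol on the face opposite to O1 and O4). 2,2-Dimethoxypropane/PPTS engages only the cis-2,3-diol to give 4-(tert-butyldimethylsilyloxy)-2,3-(isopropylidenedioxy)cyclopentan-1-ol F7. Dess–Martin oxidation then returns ketone 3.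

**Further compounds**

F1 | step 4 | methyl 2-diazo-2-[4-(tert-butyldimethylsilyloxy)-1-hydroxy-2,3-(isopropylidenedioxy)cyclopentyl]acetate (ring centres as in 3, carbinol centre unassigned) | CC1(C)O[C@@H]2[C@H](O1)C(O)(C(=[N+]=[N-])C(=O)OC)C[C@H]2O[Si](C)(C)C(C)(C)C
F2 | step 11 | methyl 3-O-(tert-butyldimethylsilyl)-5-O-[(R)-2-methylbutanoyl]shikimate | O[C@@H]1[C@H](O[Si](C)(C)C(C)(C)C)C=C(C(=O)OC)C[C@H]1OC(=O)[C@H](C)CC
F3 | step 11 | methyl 3-O-(tert-butyldimethylsilyl)-4,5-bis-O-[(R)-2-methylbutanoyl]shikimate | CC[C@@H](C)C(=O)O[C@@H]1[C@H](O[Si](C)(C)C(C)(C)C)C=C(C(=O)OC)C[C@H]1OC(=O)[C@H](C)CC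
F4 | step 11 | methyl 4,5-bis-O-[(R)-2-methylbutanoyl]shikimate | CC[C@@H](C)C(=O)O[C@@H]1[C@H](O)C=C(C(=O)OC)C[C@H]1OC(=O)[C@H](C)CC
F5 | step 1 | (1S,4R)-cis-4-(tert-butyldimethylsilyloxy)cyclopent-2-en-1-ol | O[C@@H]1C=C[C@H](O[Si](C)(C)C(C)(C)C)C1
F6 | step 1 | 4-(tert-butyldimethylsilyloxy)cyclopentane-1,2,3-triol (1,4-cis; 2,3-cis diol on the opposite face) | O[C@@H]1[C@H](O)[C@@H](O)C[C@H]1O[Si](C)(C)C(C)(C)C
F7 | step 1 | 4-(tert-butyldimethylsilyloxy)-2,3-(isopropylidenedioxy)cyclopentan-1-ol (configuration as in F6) | CC1(C)O[C@@H]2[C@H](O1)[C@@H](O)C[C@H]2O[Si](C)(C)C(C)(C)C
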